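**Retrosynthetic overview**
1. Target ⇒ desilylation; C11 from convex-face hydrogenation of an 11(13)-methylene lactone; the ten-membered ring (second ring) from ring-closing metathesis at C1=C10.
2. The C8–O ester comes from acylation of the C8 carbinol with silyl-protected (E)-4-hydroxytiglic acid 23.
3. The γ-lactone (first ring): C6–C7 and the lactone C–O bond are made together by CrCl2-mediated 2-(alkoxycarbonyl)allylation of enal 16 with bromide 9.
4. Key step: the C8–O bond, the only reagent-controlled stereocentre, is made by a new amine-catalysed enantioselective α-silyloxylation of 4-methylpent-4-enal; it then relays to C7, C6 and C11.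
5. The C4=C5 geometry and C15–O come from CuI-catalysed anti-carbomagnesiation/iodination of propargyl alcohol.

Assumption: atom labels C1–C15 follow the germacrane skeleton (C6 lactone carbinol, C7 ring-fusion carbon, C8 ester carbinol, C11 lactone α-carbon, C15 hydroxymethyl carbon), and 4-methylpent-4-enal is bought.

**Step 1**
Reactants: 1 chlorotriethylsilane; 2 urea–hydrogen peroxide (1:1)
Product: 3 bis(triethylsilyl) peroxide
Conditions: 1 (2.1 equiv), 2 (1.0 equiv), DABCO (2.2 equiv), CH2Cl2, 0 °C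
Reagents that add atoms: chlorotriethylsilane, CC[Si](Cl)(CC)CC
Why: Double O-silylation of hydrogen peroxide (nucleophilic substitution at silicon) consumes two equivalents of chlorotriethylsilane per peroxide, one on each oxygen, with DABCO as HCl scavenger, and gives the distillable silyl peroxide.

**Step 2**
Reactants: 4 4-methylpent-4-enal; 3 bis(triethylsilyl) peroxide
Product: 5 (2S)-4-methyl-2-[(triethylsilyl)oxy]pent-4-enal
Conditions: (S)-2-(triphenylmethyl)pyrrolidine (10 mol %), 4-nitrobenzoic acid (10 mol %), (CF3)2CHOH/CH2Cl2 1:4, 0 °C; used crude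
Reagents that add atoms: none
Why: Proposed new method: the (S)-2-tritylpyrrolidine enamine of 4 attacks one oxygen of the O–O bond of 3 (SN2 at oxygen, the peroxide polarised by hydrogen bonding to (CF3)2CHOH and the acid co-catalyst), expelling triethylsilanol and giving an α-silyloxy iminium ion that hydrolyses to 5, the trityl group blocking one enamine face so that oxygen enters on the other and sets C8 as S; the closest known reaction is the amine-catalysed enantioselective α-benzoyloxylation of aldehydes with dibenzoyl peroxide, and silyl peroxides are known to transfer a silyloxy group to enolates and organometallic carbanions.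

**Step 3**
Reactants: 5 (2S)-4-methyl-2-[(triethylsilyl)oxy]pent-4-enal; 6 methyl prop-2-ynoate
Product: 8 methyl (4S)-3-hydroxy-6-methyl-2-methylidene-4-[(triethylsilyl)oxy]hept-6-enoate (C3 epimers), via aluminoacrylate 7 (not isolated)
Conditions: i-Bu2AlH, N-methylmorpholine N-oxide, THF, 0 °C; then 5, 0 °C to rt; aq. KNaC4H4O6 work-up
Reagents that add atoms: none
Why: Hydroalumination of the propiolate gives the α-aluminoacrylate, which adds to the aldehyde (vinylalumination, a base-free equivalent of the Morita–Baylis–Hillman reaction) without epimerising C8; the new carbinol centre is uncontrolled and is erased in step 4.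

**Step 4**
Reactants: 8 methyl (4S)-3-hydroxy-6-methyl-2-methylidene-4-[(triethylsilyl)oxy]hept-6-enoate (C3 epimers)
Product: 9 methyl (2Z,4S)-2-(bromomethyl)-6-methyl-4-[(triethylsilyl)oxy]hepta-2,6-dienoate
Conditions: NBS, Me2S, CH2Cl2, 0 °C to rt
Reagents that add atoms: N-bromosuccinimide, O=C1CCC(=O)N1Br
Why: Bromosulfonium activation of the allylic alcohol and SN2′ attack of bromide (allylic transposition) give the thermodynamically preferred (Z)-2-(bromomethyl)enoate under neutral conditions that leave C8 and the silyl ether untouched.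

**Step 5**
Reactants: 10 prop-2-yn-1-ol; 11 but-3-en-1-ylmagnesium bromide
Product: 13 (2Z)-2-(but-3-en-1-yl)-3-iodoprop-2-en-1-ol, via alkenylmagnesium chelate 12 (not isolated)
Conditions: 11 (2.2 equiv), CuI (10 mol %), Et2O, −10 °C to rt; then I2, THF, −20 °C
Reagents that add atoms: iodine, II
Why: Alkoxide-directed CuI-catalysed anti-carbomagnesiation of the propargylic alcohol (the first equivalent of 11 deprotonates the hydroxyl) puts magnesium cis to CH2O in a five-membered chelate, and iodination with retention fixes the C4=C5 geometry (C15 cis to the future C6).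

**Step 6**
Reactants: 13 (2Z)-2-(but-3-en-1-yl)-3-iodoprop-2-en-1-ol
Product: 14 tert-butyl{[(2Z)-2-(but-3-en-1-yl)-3-iodoprop-2-en-1-yl]oxy}dimethylsilane
Conditions: TBSCl, imidazole, DMF, rt
Reagents that add atoms: tert-butyldimethylsilyl chloride, CC(C)(C)[Si](C)(C)Cl
Why: Standard silylation of the primary allylic alcohol (C15–O) with no stereochemical consequence.

**Step 7**
Reactants: 14 tert-butyl{[(2Z)-2-(but-3-en-1-yl)-3-iodoprop-2-en-1-yl]oxy}dimethylsilane
Product: 16 (2Z)-3-({[tert-butyl(dimethyl)silyl]oxy}methyl)hepta-2,6-dienal, via alkenylmagnesium chloride 15 (not isolated)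
Conditions: i-PrMgCl·LiCl, THF, 0 °C; then DMF, 0 °C to rt; aq. NH4Cl
Reagents that add atoms: N,N-dimethylformamide, CN(C)C=O
Why: Iodine–magnesium exchange proceeds with retention of alkene geometry, alkenylmagnesium chloride 15 avoids the O-to-C silyl shift of the lithium analogue, and Bouveault formylation gives the Z-enal.

**Step 8**
Reactants: 9 methyl (2Z,4S)-2-(bromomethyl)-6-methyl-4-[(triethylsilyl)oxy]hepta-2,6-dienoate; 16 (2Z)-3-({[tert-butyl(dimethyl)silyl]oxy}methyl)hepta-2,6-dienal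
Product: 19 (4S,5R)-5-[(1Z)-2-({[tert-butyl(dimethyl)silyl]oxy}methyl)hexa-1,5-dien-1-yl]-4-[(1S)-1-hydroxy-3-methylbut-3-en-1-yl]-3-methylideneoxolan-2-one, via seco hydroxy ester 17 (not isolated), via triethylsilyl lactone 18 (not isolated)
Conditions: CrCl2 (4 equiv), THF, 0 °C to rt; then PPTS, MeOH, 0 °C
Reagents that add atoms: none
Why: Nozaki–Hiyama 2-(alkoxycarbonyl)allylation through a chair transition state, with the C8 substituent of the Z-allylchromium dichloride axial, gives the 6,7-syn adduct and hence the cis lactone once the CrCl2-bound alkoxide attacks the ester (lactone C–O bond); with C8–H eclipsing the alkene (allylic 1,3-strain) the aldehyde approaches anti to the C9 methylene, which places C7 anti to C8–O, and PPTS/MeOH then cleaves only the triethylsilyl ether.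

**Step 9**
Reactants: 20 2-{[tert-butyl(dimethyl)silyl]oxy}acetaldehyde; 21 ethyl 2-(triphenylphosphoranylidene)propanoate
Product: 22 ethyl (2E)-4-{[tert-butyl(dimethyl)silyl]oxy}-2-methylbut-2-enoate
Conditions: CH2Cl2, rt
Reagents that add atoms: none
Why: Wittig olefination with a stabilised α-methyl ylide gives the E-trisubstituted enoate.

**Step 10**
Reactants: 22 ethyl (2E)-4-{[tert-butyl(dimethyl)silyl]oxy}-2-methylbut-2-enoate
Product: 23 (2E)-4-{[tert-butyl(dimethyl)silyl]oxy}-2-methylbut-2-enoic acid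
Conditions: LiOH, THF/MeOH/H2O, 0 °C to rt; then 1 M HCl to pH 4
Reagents that add atoms: lithium hydroxide, [Li+].[OH-]
Why: Saponification of the ethyl ester leaves the silyl ether and the alkene geometry intact.

**Step 11**
Reactants: 19 (4S,5R)-5-[(1Z)-2-({[tert-butyl(dimethyl)silyl]oxy}methyl)hexa-1,5-dien-1-yl]-4-[(1S)-1-hydroxy-3-methylbut-3-en-1-yl]-3-methylideneoxolan-2-one; 23 (2E)-4-{[tert-butyl(dimethyl)silyl]oxy}-2-methylbut-2-enoic acid
Product: 24 (1S)-1-[(2R,3S)-2-[(1Z)-2-({[tert-butyl(dimethyl)silyl]oxy}methyl)hexa-1,5-dien-1-yl]-4-methylidene-5-oxooxolan-3-yl]-3-methylbut-3-en-1-yl (2E)-4-{[tert-butyl(dimethyl)silyl]oxy}-2-methylbut-2-enoate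
Conditions: DCC, DMAP (20 mol %), CH2Cl2, 0 °C to rt
Reagents that add atoms: none
Why: Steglich esterification acylates the only free hydroxyl (C8–OH) with retention at C8.

**Step 12**
Reactants: 24 (1S)-1-[(2R,3S)-2-[(1Z)-2-({[tert-butyl(dimethyl)silyl]oxy}methyl)hexa-1,5-dien-1-yl]-4-methylidene-5-oxooxolan-3-yl]-3-methylbut-3-en-1-yl (2E)-4-{[tert-butyl(dimethyl)silyl]oxy}-2-methylbut-2-enoate
Product: 25 (3aS,4S,6Z,10Z,11aR)-10-({[tert-butyl(dimethyl)silyl]oxy}methyl)-6-methyl-3-methylidene-2-oxo-2,3,3a,4,5,8,9,11a-octahydrocyclodeca[b]furan-4-yl (2E)-4-{[tert-butyl(dimethyl)silyl]oxy}-2-methylbut-2-enoate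
Conditions: second-generation Grubbs catalyst RuCl2(PCy3)(H2IMes)(=CHPh) (15 mol %), toluene (0.001 M), 80 °C
Reagents that add atoms: none
Why: Ring-closing metathesis starts at the monosubstituted C1 vinyl group and closes on the 1,1-disubstituted C10 alkene, the ten-membered ring accepting the trisubstituted alkene as its less strained Z (ring-cis) isomer, while the trisubstituted alkenes and the electron-poor exocyclic methylene are much poorer partners.

**Step 13**
Reactants: 25 (3aS,4S,6Z,10Z,11aR)-10-({[tert-butyl(dimethyl)silyl]oxy}methyl)-6-methyl-3-methylidene-2-oxo-2,3,3a,4,5,8,9,11a-octahydrocyclodeca[b]furan-4-yl (2E)-4-{[tert-butyl(dimethyl)silyl]oxy}-2-methylbut-2-enoate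
Product: 26 (3S,3aS,4S,6Z,10Z,11aR)-10-({[tert-butyl(dimethyl)silyl]oxy}methyl)-3,6-dimethyl-2-oxo-2,3,3a,4,5,8,9,11a-octahydrocyclodeca[b]furan-4-yl (2E)-4-{[tert-butyl(dimethyl)silyl]oxy}-2-methylbut-2-enoate
Conditions: H2 (1 atm), RhCl(PPh3)3 (10 mol %), benzene/EtOH 1:1, rt
Reagents that add atoms: none
Why: Homogeneous hydrogenation with RhCl(PPh3)3 reduces only the unhindered 1,1-disubstituted exocyclic alkene, and syn delivery of H2 from the convex face of the cis-fused lactone (the face of H6 and H7) sets C11 as S with the methyl cis to C8.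

**Step 14**
Reactants: 26 (3S,3aS,4S,6Z,10Z,11aR)-10-({[tert-butyl(dimethyl)silyl]oxy}methyl)-3,6-dimethyl-2-oxo-2,3,3a,4,5,8,9,11a-octahydrocyclodeca[b]furan-4-yl (2E)-4-{[tert-butyl(dimethyl)silyl]oxy}-2-methylbut-2-enoate
Product: 27 (3S,3aS,4S,6Z,10Z,11aR)-10-(hydroxymethyl)-3,6-dimethyl-2-oxo-2,3,3a,4,5,8,9,11a-octahydrocyclodeca[b]furan-4-yl (2E)-4-hydroxy-2-methylbut-2-enoate (CNP0222998.3)
Conditions: HF·pyridine, pyridine, THF, 0 °C to rt
Reagents that add atoms: none
Why: Buffered fluoride desilylation removes both primary allylic silyl ethers without touching the lactone, the ester or any stereocentre.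

**Compound list**
1 | chlorotriethylsilane | CC[Si](Cl)(CC)CC | starting material
2 | urea–hydrogen peroxide (1:1) | NC(N)=O.OO | starting material
3 | bis(triethylsilyl) peroxide | CC[Si](CC)(CC)OO[Si](CC)(CC)CC | intermediate
4 | 4-methylpent-4-enal | O=CCCC(C)=C | starting material
5 | (2S)-4-methyl-2-[(triethylsilyl)oxy]pent-4-enal | O=C[C@@H](O[Si](CC)(CC)CC)CC(C)=C | intermediate
6 | methyl prop-2-ynoate | C#CC(=O)OC | starting material
7 | methyl 2-[bis(2-methylpropyl)alumanyl]prop-2-enoate | C=C([Al](CC(C)C)CC(C)C)C(=O)OC | intermediate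
8 | methyl (4S)-3-hydroxy-6-methyl-2-methylidene-4-[(triethylsilyl)oxy]hept-6-enoate (C3 epimers) | C=C(C(=O)OC)C(O)[C@@H](O[Si](CC)(CC)CC)CC(C)=C | intermediate
9 | methyl (2Z,4S)-2-(bromomethyl)-6-methyl-4-[(triethylsilyl)oxy]hepta-2,6-dienoate | COC(=O)/C(CBr)=C/[C@@H](O[Si](CC)(CC)CC)CC(C)=C | intermediate
10 | prop-2-yn-1-ol | C#CCO | starting material
11 | but-3-en-1-ylmagnesium bromide | C=CCC[Mg]Br | starting material
12 | bromomagnesium (2Z)-3-(bromomagnesio)-2-(but-3-en-1-yl)prop-2-en-1-olate | Br[Mg]OC/C(CCC=C)=C\[Mg]Br | intermediate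
13 | (2Z)-2-(but-3-en-1-yl)-3-iodoprop-2-en-1-ol | OC/C(CCC=C)=C\I | intermediate
14 | tert-butyl{[(2Z)-2-(but-3-en-1-yl)-3-iodoprop-2-en-1-yl]oxy}dimethylsilane | CC(C)(C)[Si](C)(C)OC/C(CCC=C)=C\I | intermediate
15 | [(1Z)-2-({[tert-butyl(dimethyl)silyl]oxy}methyl)hexa-1,5-dien-1-yl]magnesium chloride | CC(C)(C)[Si](C)(C)OC/C(CCC=C)=C\[Mg]Cl | intermediate
16 | (2Z)-3-({[tert-butyl(dimethyl)silyl]oxy}methyl)hepta-2,6-dienal | CC(C)(C)[Si](C)(C)OC/C(CCC=C)=C\C=O | intermediate
17 | methyl (3R,4R,5Z)-6-({[tert-butyl(dimethyl)silyl]oxy}methyl)-4-hydroxy-2-methylidene-3-[(1S)-3-methyl-1-[(triethylsilyl)oxy]but-3-en-1-yl]deca-5,9-dienoate | C=CCC/C(CO[Si](C)(C)C(C)(C)C)=C/[C@@H](O)[C@H]([C@@H](O[Si](CC)(CC)CC)CC(C)=C)C(=C)C(=O)OC | intermediate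
18 | (4R,5R)-5-[(1Z)-2-({[tert-butyl(dimethyl)silyl]oxy}methyl)hexa-1,5-dien-1-yl]-3-methylidene-4-[(1S)-3-methyl-1-[(triethylsilyl)oxy]but-3-en-1-yl]oxolan-2-one | C=CCC/C(CO[Si](C)(C)C(C)(C)C)=C/[C@H]1OC(=O)C(=C)[C@H]1[C@@H](O[Si](CC)(CC)CC)CC(C)=C | intermediate
19 | (4S,5R)-5-[(1Z)-2-({[tert-butyl(dimethyl)silyl]oxy}methyl)hexa-1,5-dien-1-yl]-4-[(1S)-1-hydroxy-3-methylbut-3-en-1-yl]-3-methylideneoxolan-2-one | C=CCC/C(CO[Si](C)(C)C(C)(C)C)=C/[C@H]1OC(=O)C(=C)[C@H]1[C@@H](O)CC(C)=C | intermediate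
20 | 2-{[tert-butyl(dimethyl)silyl]oxy}acetaldehyde | CC(C)(C)[Si](C)(C)OCC=O | starting material
21 | ethyl 2-(triphenylphosphoranylidene)propanoate | CCOC(=O)C(C)=P(c1ccccc1)(c1ccccc1)c1ccccc1 | starting material
22 | ethyl (2E)-4-{[tert-butyl(dimethyl)silyl]oxy}-2-methylbut-2-enoate | CCOC(=O)/C(C)=C/CO[Si](C)(C)C(C)(C)C | intermediate
23 | (2E)-4-{[tert-butyl(dimethyl)silyl]oxy}-2-methylbut-2-enoic acid | OC(=O)/C(C)=C/CO[Si](C)(C)C(C)(C)C | intermediate
24 | (1S)-1-[(2R,3S)-2-[(1Z)-2-({[tert-butyl(dimethyl)silyl]oxy}methyl)hexa-1,5-dien-1-yl]-4-methylidene-5-oxooxolan-3-yl]-3-methylbut-3-en-1-yl (2E)-4-{[tert-butyl(dimethyl)silyl]oxy}-2-methylbut-2-enoate | C=CCC/C(CO[Si](C)(C)C(C)(C)C)=C/[C@H]1OC(=O)C(=C)[C@H]1[C@@H](OC(=O)/C(C)=C/CO[Si](C)(C)C(C)(C)C)CC(C)=C | intermediate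
25 | (3aS,4S,6Z,10Z,11aR)-10-({[tert-butyl(dimethyl)silyl]oxy}methyl)-6-methyl-3-methylidene-2-oxo-2,3,3a,4,5,8,9,11a-octahydrocyclodeca[b]furan-4-yl (2E)-4-{[tert-butyl(dimethyl)silyl]oxy}-2-methylbut-2-enoate | C/C1=C/CC/C(CO[Si](C)(C)C(C)(C)C)=C/[C@H]2OC(=O)C(=C)[C@H]2[C@@H](OC(=O)/C(C)=C/CO[Si](C)(C)C(C)(C)C)C1 | intermediate
26 | (3S,3aS,4S,6Z,10Z,11aR)-10-({[tert-butyl(dimethyl)silyl]oxy}methyl)-3,6-dimethyl-2-oxo-2,3,3a,4,5,8,9,11a-octahydrocyclodeca[b]furan-4-yl (2E)-4-{[tert-butyl(dimethyl)silyl]oxy}-2-methylbut-2-enoate | C/C1=C/CC/C(CO[Si](C)(C)C(C)(C)C)=C/[C@H]2OC(=O)[C@@H](C)[C@H]2[C@@H](OC(=O)/C(C)=C/CO[Si](C)(C)C(C)(C)C)C1 | intermediate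
27 | (3S,3aS,4S,6Z,10Z,11aR)-10-(hydroxymethyl)-3,6-dimethyl-2-oxo-2,3,3a,4,5,8,9,11a-octahydrocyclodeca[b]furan-4-yl (2E)-4-hydroxy-2-methylbut-2-enoate | C/C1=C/CC/C(CO)=C/[C@H]2OC(=O)[C@@H](C)[C@H]2[C@@H](OC(=O)/C(C)=C/CO)C1 | target

**Step count**
Total: 14 steps. Longest linear sequence: 9 steps (1, 2, 3, 4, 8, 11, 12, 13, 14).

**Three steps most likely to fail**

Step 2, the new silyloxylation. The silyl peroxide may be too weak an electrophile for an enamine, or may oxidise the amine catalyst; if the sense of induction is reversed, the (R) catalyst is used instead. The fallback uses known chemistry and sets out from 4. D-Proline-catalysed α-aminoxylation with nitrosobenzene and reduction with NaBH4 in the same flask give (2S)-4-methyl-2-[(phenylamino)oxy]pent-4-en-1-ol F1. Zn dust in acetic acid cleaves the N–O bond to (2S)-4-methylpent-4-ene-1,2-diol F2. Et3SiCl and imidazole give the bis(triethylsilyl) ether (2S)-4-methyl-1,2-bis[(triethylsilyl)oxy]pent-4-ene F3. Swern oxidation, which oxidises a primary triethylsilyl ether directly to the aldehyde, brings the material back to the route at 5.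

Step 8, the CrCl2 allylation. The risks are 1,4-elimination of the silyloxy group from the allylchromium dichloride, and the wrong relative configuration at C6/C7 or at C7/C8. The fallback sets out from 9 and replaces the allylchromium dichloride by an allylboronate, which cannot eliminate and reacts only through a closed six-membered transition state. Borylation with B2pin2 and Pd2(dba)3 gives methyl (2E,4S)-6-methyl-2-[(4,4,5,5-tetramethyl-1,3,2-dioxaborolan-2-yl)methyl]-4-[(triethylsilyl)oxy]hepta-2,6-dienoate F4, with the boryl-methyl group still cis to C8. Allylboration of 16 catalysed by Sc(OTf)3, then PPTS in MeOH for lactonisation and removal of the triethylsilyl group, returns to the route at 19.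

Step 12, the ring-closing metathesis. The cis-fused lactone may hold the two alkenes apart, so that dimers form, or the E isomer may appear. The fallback reverses the order of ring formation and sets out from 9 and 16. The CrCl2 coupling is run with Me3SiCl so that the CrCl2-bound alkoxide is trapped as methyl (3S,4R,5Z)-6-({[tert-butyl(dimethyl)silyl]oxy}methyl)-2-methylidene-3-[(1S)-3-methyl-1-[(triethylsilyl)oxy]but-3-en-1-yl]-4-[(trimethylsilyl)oxy]deca-5,9-dienoate F5. Metathesis of this open-chain ester with RuCl2(PCy3)(H2IMes)(=CHPh) gives methyl 2-[(1S,2R,3Z,7Z,10S)-4-({[tert-butyl(dimethyl)silyl]oxy}methyl)-8-methyl-10-[(triethylsilyl)oxy]-2-[(trimethylsilyl)oxy]cyclodeca-3,7-dien-1-yl]prop-2-enoate F6. PPTS in MeOH first removes the trimethylsilyl ether, and the freed C6–OH lactonises to (3aR,4S,6Z,10Z,11aR)-10-({[tert-butyl(dimethyl)silyl]oxy}methyl)-6-methyl-3-methylidene-4-[(triethylsilyl)oxy]-3a,4,5,8,9,11a-hexahydrocyclodeca[b]furan-2(3H)-one F7. Longer exposure removes the triethylsilyl ether to give (3aS,4S,6Z,10Z,11aR)-10-({[tert-butyl(dimethyl)silyl]oxy}methyl)-4-hydroxy-6-methyl-3-methylidene-3a,4,5,8,9,11a-hexahydrocyclodeca[b]furan-2(3H)-one F8. Esterification with 23 (DCC, DMAP) returns to the route at 25.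

**Further compounds**
F1 | step 2 | (2S)-4-methyl-2-[(phenylamino)oxy]pent-4-en-1-ol | OC[C@@H](ONc1ccccc1)CC(C)=C
F2 | step 2 | (2S)-4-methylpent-4-ene-1,2-diol | OC[C@@H](O)CC(C)=C
F3 | step 2 | (2S)-4-methyl-1,2-bis[(triethylsilyl)oxy]pent-4-ene | CC[Si](CC)(CC)OC[C@@H](O[Si](CC)(CC)CC)CC(C)=C
F4 | step 8 | methyl (2E,4S)-6-methyl-2-[(4,4,5,5-tetramethyl-1,3,2-dioxaborolan-2-yl)methyl]-4-[(triethylsilyl)oxy]hepta-2,6-dienoate | COC(=O)/C(CB1OC(C)(C)C(C)(C)O1)=C/[C@@H](O[Si](CC)(CC)CC)CC(C)=C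
F5 | step 12 | methyl (3S,4R,5Z)-6-({[tert-butyl(dimethyl)silyl]oxy}methyl)-2-methylidene-3-[(1S)-3-methyl-1-[(triethylsilyl)oxy]but-3-en-1-yl]-4-[(trimethylsilyl)oxy]deca-5,9-dienoate | C=CCC/C(CO[Si](C)(C)C(C)(C)C)=C/[C@@H](O[Si](C)(C)C)[C@H]([C@@H](O[Si](CC)(CC)CC)CC(C)=C)C(=C)C(=O)OC
F6 | step 12 | methyl 2-[(1S,2R,3Z,7Z,10S)-4-({[tert-butyl(dimethyl)silyl]oxy}methyl)-8-methyl-10-[(triethylsilyl)oxy]-2-[(trimethylsilyl)oxy]cyclodeca-3,7-dien-1-yl]prop-2-enoate | C/C1=C/CC/C(CO[Si](C)(C)C(C)(C)C)=C/[C@@H](O[Si](C)(C)C)[C@H]([C@@H](O[Si](CC)(CC)CC)C1)C(=C)C(=O)OC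
F7 | step 12 | (3aR,4S,6Z,10Z,11aR)-10-({[tert-butyl(dimethyl)silyl]oxy}methyl)-6-methyl-3-methylidene-4-[(triethylsilyl)oxy]-3a,4,5,8,9,11a-hexahydrocyclodeca[b]furan-2(3H)-one | C/C1=C/CC/C(CO[Si](C)(C)C(C)(C)C)=C/[C@H]2OC(=O)C(=C)[C@H]2[C@@H](O[Si](CC)(CC)CC)C1
F8 | step 12 | (3aS,4S,6Z,10Z,11aR)-10-({[tert-butyl(dimethyl)silyl]oxy}methyl)-4-hydroxy-6-methyl-3-methylidene-3a,4,5,8,9,11a-hexahydrocyclodeca[b]furan-2(3H)-one | C/C1=C/CC/C(CO[Si](C)(C)C(C)(C)C)=C/[C@H]2OC(=O)C(=C)[C@H]2[C@@H](O)C1
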